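The reading comes at 1.5 min, and the half-life of X by the step to D alone is 0.20 min, shorter than that time. So the question for these flasks is where X goes.

| setting | north | north-east | north-west | south-west |
|---|---|---|---|---|
| X | 0.12 M (fed, over 1.20 min) | 0.12 M | 0.12 M | 0.12 M |
| Q | 0.120 M | 0.120 M (fed, over 1.20 min) | 0.120 M | 0.120 M |
| time | 1.5 min | 1.5 min |  | 1.5 min |
| remark | all but X at the start; X goes in evenly over 1.20 min, the run ends at 1.5 min | all but Q at the start; Q goes in evenly over 1.20 min, the run ends at 1.5 min | a single well-mixed tank run continuously and read at steady state, 1.5 min in it on average | a closed flask charged with all of it at once and left for 1.5 min |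

    X ⇌ J (K1 = 0.64, k1 = 0.098 s⁻¹)
    X → D (k2 = 0.057 s⁻¹)
    Q + J → Q.J (k3 = 0.82 L mol⁻¹ s⁻¹)
    Q.J → G (k4 = 0.034 s⁻¹)
    Q.J ⇌ E (K5 = 0.69, k5 = 0.052 s⁻¹)
    Q.J → L (k6 = 0.040 s⁻¹)

- the set-up with the highest amount of D at the outlet or at the end, in percent of the X put in ("none" if the first two lie within 2 percentage points) (north / north-east / north-west / south-west / none)
- amount of D at the outlet or at the end, in percent of the X put in, north
- amount of D at the outlet or at the end, in percent of the X put in, north-east
- amount of D at the outlet or at the end, in percent of the X put in, north-west
- amount of D at the outlet or at the end, in percent of the X put in, south-west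

- the stated concentrations are those of everything mixed, before any reaction; amounts are the same in each set-up
- the feed brings no volume worth counting
- run time (north): 1.5 min

One thing looks contradictory. X enters J at 0.098 s⁻¹, faster than it enters D at 0.057 s⁻¹, and Q is charged level with X, yet D ought to be the main product. J clears this up: Q at its full charge captures J at 0.0984 s⁻¹, and J falls back to X at 0.153 s⁻¹, faster than that capture.

The concentration that sets the order of the capture is Q*, the level of Q at which capture equals return, 0.187 M. Well below Q* the capture is close to first order in Q. With J taken at a quasi-steady level, X drains through J at its forward constant times [Q]/([Q]+Q*), which at the charged level is 0.0383 s⁻¹, slower than the step to D. The selectivity S, the share of X reaching D, is the constant to D over the sum of that constant and this drain, here 59.8 %.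

In south-west, each X that misses D takes one Q, so the midpoint between the first and last level of Q is about 0.0959 M, and taking that level as a rough working value gives S = 63.2 %. A second pass gives 0.0979 M and 62.8 %. In north-east, the feed has brought only 0.0292 M of Q by the time 17.5 s, the inverse of the constant to D, so S is near 81.1 %. This reckoning therefore puts north-east above south-west and stops short of north and north-west.

The forecast gives 58.5 % for north, 76 % for north-east, 56 % for north-west and 63 % for south-west, with north-east best, on the ground of "keeping Q scarce while X is present". Its north-east figure stands 5.1 percentage points below the reckoning here.

The simulation gives 58.8 % for north, 80.3 % for north-east, 55.8 % for north-west and 62.9 % for south-west, so north-east is best. South-west ends with 0.0759 M of Q, still below Q*.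

The neighbour of south-west charged with 0.030 M of Q takes the same reckoning. Its charged level gives S = 80.8 %. The midpoint Q of 0.0185 M gives 86.6 %, and the second pass at 0.0220 M gives 84.7 %. The neighbour itself reads 83.1 % of D, with 44 % of its Q left. At that reading it still holds 1.66 % of X and 1.28 % of J.

The constants used here come from no measurement; the flask was simulated.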